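(The constants used here stand for no real mixture; the run is a simulation.)

The ratio I carry through this flask is Z offered per L charged.

L 0.10 M; X 0.130 M; time 10 d; volume of the second phase over the first 2.0

    Z ⇌ X, rate k1*([Z] - [X]/K1) per volume of the first phase (K1 = 0.33, k1 = 7.2 × 10⁻⁶ s⁻¹)
    L + Z → L.Z (k2 = 0.0084 M⁻¹ s⁻¹)
    Z + L.Z → Z.L.Z (k3 = 0.010 M⁻¹ s⁻¹)
    D ⇌ L.Z, rate k4*(cs4 - [L.Z]) while solid is left; crystals form when [L.Z] > cs4 (cs4 = 3.0 mM, k4 = 2.9 × 10⁻⁴ s⁻¹)
    2 L → L2 (k5 = 8.0 × 10⁻⁵ M⁻¹ s⁻¹)

- percent here means L units held: one L2 counts as two
- what is said of L.Z includes D
- two of one species on the left: rate k times its square, two consumed each time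
- in the second phase: X; everything else is in the first
- charges count per volume of the first phase; a concentration in a rate is the amount of a species over the volume of its own phase; every rate counts per litre of the first phase
- D is a solid; its amount is given per volume of the solution
- run time (flask): 10 d

- south-east: doubling the transfer coefficient of step 1, all else as stated
- north: doubling the amount of X, all else as stated
- north-east: doubling the dissolution coefficient of step 4, all else as stated
- south-west: doubling the solubility in step 4, all else as stated

- the L.Z and D together standing at 10 d, as a percentage of the L charged
- the change that raises the amount of L.Z and D together at 10 d, in percent of the L charged most ("none" if none brings more than 2 percentage points) (south-east / north / north-east / south-west / none)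
- amount of L.Z and D together at 10 d, in percent of the L charged, after south-east

I count in fractions of the L charged. The flask offers 1.30 of Z per L, and I call this the Z budget, r. L.Z costs one Z and Z.L.Z two, so if L2 takes a share d and Z is finally used up, then y = 2(1 − d) − r.

Now d. X crosses with a lifetime of 1.06 d, so Z arrives at first at 1.23 d⁻¹, while the dimerisation takes 1.38 d⁻¹. Their ratio is 1.13. I let the fed Z go to L, which, at its charge, takes it 28.0 times faster than L.Z at its solubility does; that is a selectivity factor. The dimer rate drifts with the square of the L left, so its share of L's loss sinks from 53.1% at the start to 22.0% with half the L left. Simpson weighting over L gives d = 23.5%, hence y = 23.0%.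

The weak link is the steady feed. While L lasts it draws 58.8% of the budget, so the mean feed is about 70.6% of its first value. The ratio becomes 1.60, d becomes 29.3%, and I commit to y = 11.4%. South-east halves the ratio to 0.564; with a mean feed of 67.0% it gives 31.6%. North lifts the budget to 2.60, and the crystal constants stand nowhere in the rule, so I choose south-east.

The forecast says 10%, south-east and 30%, holding that “Doubling the transfer coefficient roughly halves that dimer loss”. The simulation gives 10.4%, south-east with a gain of 18 percentage points, and 28.3%.

In this flask L2 stands at 29.9% and X at 0.0688% of its charge, so the rule returns 10.2%. The low y of this flask comes from two steps acting together, the reaction of Z + L.Z to Z.L.Z and the reaction of 2 L to L2: y is 72.0% without the first and 69.9% without the second, against 10.4% with both.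

In the neighbour flask with 0.25 M of L, the budget is 0.520 and the ratio 7.05. With a mean feed of 58.8% the same reckoning gives 17.3%; the simulation gives 24.9%, with L2 at 61.6%.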